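| flask | substrate | coupling partner | precatalyst | remark | time |
|---|---|---|---|---|---|
| green | 0.027 M | 0.70 equiv | 10 mol% | run made earlier |  |
| red | 0.027 M | 0.98 equiv | 10 mol% | run made earlier |  |
| grey | 0.027 M | 1.5 equiv | 10 mol% | run made earlier |  |
| summer | 0.027 M | 0.700 equiv (fed, over 3.20 min) | 10 mol% | all but coupling partner at the start; coupling partner goes in evenly over 3.20 min, the run ends at 4.0 min | 4.0 min |
| winter | 0.027 M | 0.700 equiv | 10 mol% | a single well-mixed tank run continuously and read at steady state, 4.0 min in it on average |  |
| dusk | 0.027 M (fed, over 3.20 min) | 0.700 equiv | 10 mol% | all but substrate at the start; substrate goes in evenly over 3.20 min, the run ends at 4.0 min | 4.0 min |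
| autumn | 0.027 M | 0.700 equiv | 10 mol% | everything together in a closed stirred flask, run for 4.0 min | 4.0 min |

| run | time / min | target / % |
|---|---|---|
| green | 0.200 | 0 |
| green | 0.333 | 1.0 |
| green | 0.667 | 4.5 |
| green | 1.33 | 14.8 |
| green | 2.50 | 29.3 |
| red | 1.00 | 12.9 |
| red | 2.00 | 29.9 |
| red | 3.00 | 41.7 |
| red | 4.00 | 49.8 |
| red | 5.00 | 58.3 |
| grey | 1.00 | 20.4 |
| grey | 2.00 | 41.5 |
| grey | 3.00 | 56.3 |
| grey | 4.00 | 68.5 |
| grey | 5.00 | 75.9 |

(scatter of a reading: 1 percentage point)

- the stated concentrations are those of everything mixed, before any reaction; amounts are the same in each set-up
- the numbers in the tables scatter with a standard deviation of 1 percentage point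
- the feed brings no volume worth counting
- the earlier runs were made in a closed, stirred flask

- the set-up with the highest amount of target at the outlet or at the end, in percent of the substrate put in ("none" if the first two lie within 2 percentage points) (summer / winter / dusk / autumn / none)
- amount of target at the outlet or at the end, in percent of the substrate put in, summer
- amount of target at the outlet or at the end, in percent of the substrate put in, winter
- amount of target at the outlet or at the end, in percent of the substrate put in, dusk
- amount of target at the outlet or at the end, in percent of the substrate put in, autumn

- Time was my way in: the red run held substrate and coupling partner nearly equal, so I replaced both by their common level, 0.990 of the substrate charge less the target formed, and the reciprocal of that level climbed almost straight, with a slope of 0.337 min⁻¹ between 2.00 min and 5.00 min.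
- Drawn back, this line met its starting value at 0.702 min, a lag I took as the activation of precatalyst, and both figures are readings that carry the scatter.
- For autumn I carried one number, 1.11, the clock, which is the slope multiplied by the time left after the lag, a Damköhler number in the usual term.
- In my first extreme the levels stayed at their starting values, which gave 0.777, more than the 0.700 of coupling partner charged, so the ceiling was that limiting reagent.
- In my second extreme the reaction ran at its final levels, as in the winter tank, where a clock of 1.15 gave 30.9 %.
- For the closed autumn flask integration gave me 39.8 %, more than the tank, and in that reckoning the product of levels fell from 0.700 to 0.182 and averaged 0.359, between my two extremes.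
- I reckoned neither dosed flask; the forecast named autumn best, with autumn at 39.7 %, winter at 30.9 %, summer at 31.2 % and dusk at 31.5 %, saying that “dosing starves the bimolecular rate”.

    precatalyst ⇌ catalyst (K = 5.20, k = 0.0210 s⁻¹)
    2 substrate → homo dimer (k = 2.50 × 10⁻⁴ M⁻¹ s⁻¹)
    substrate + coupling partner + catalyst → catalyst + target (k = 88.0 M⁻² s⁻¹)

- Autumn gave 39.1 %, which was 8.2 percentage points more than dusk at 30.9 %, while summer gave 30.6 % and winter 30.4 %. Autumn's figure came from the falling level of coupling partner together with the time given, since with that level held the same flask gave 52.9 %, and left until 40.0 min it gave 69.5 %. Autumn's result, run back through my formula, implied a clock of 1.07 against my 1.11. The red recipe with coupling partner cut to 0.700 equiv had a clock of 1.45 at 5.00 min, which gave 45.1 %, and that flask stood at 44.4 %.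

The numbers in the tables come from a simulation with constants of no real substance, and the scatter is random.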